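# Proposed synthesis of trans-kumausyne

## The problem

trans-Kumausyne is an unbranched C15 chain, numbered here from the alkyne CH (C1) to the methyl group (C15), folded once into ring A, the oxolane O1–C6–C7–C8–C9. The task is therefore chain construction on both sides of a 2,3,5-trisubstituted tetrahydrofuran.

Ring A carries its three substituents on one face: the (E)-pent-2-en-4-ynyl chain at C6, the acetate at C7 and the bromohexenyl chain at C9. A fourth stereocentre, C10, lies outside the ring, and all four centres are R.

C9 is the natural anchor. Taken from the chiral pool, it can set C7 through a hydroxyl-directed 1,3-anti reduction, C7 can then fix C6 through a cis-fused lactone, and C9 must control C10 by 1,2-induction.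

The fragile parts are:
- the secondary bromide at C10, which is β to the ring oxygen and next to an allylic CH2, so elimination to a conjugated diene and participation of O1 both threaten it;
- the terminal conjugated enyne and the acetate, which are sensitive to base;
- the two E alkenes, which should be made with control of geometry and not by separation;
- the C9 aldehyde needed on the way, which can epimerise.

The bromide is therefore introduced last and with inversion, which requires a (10S) carbinol, anti to the C9–O1 bond.

The feature that allows a short answer is C10–C15. A heteroatom-bearing carbon on ring A that carries an (E)-pent-2-enyl chain is the sum of one aldehyde carbon (C10), buta-1,3-diene (C11–C14) and one methyl group (C15).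

## Retrosynthesis

**C10–Br.** The target 24 is cut first at C10–Br, giving the (10S) alcohol 23. An Appel-type substitution with inversion is preferred to any earlier bromination because every other step would then have to tolerate an eliminable bromide. 23 differs from 24 only by OH for Br. The forward step must be a clean SN2 reaction at a hindered secondary centre.

**Enyne and acetate.** 23 goes back to the bis-silylated acetate 22 and the alcohol 21, which separates O7 (acetate) from O10 (silyl ether). 21 is cut at C2–C3 into the (E)-iodoalkene 19 and trimethylsilylacetylene 20 (Sonogashira coupling). 19 is cut at C3=C4 into the lactol 16 and iodoform 17 (Takai olefination through the open hydroxy aldehyde 18). A one-step propargyl ylide olefination was set aside because it gives E/Z mixtures. The lactol comes from lactone 15, the silyl ether of 14. The lactone does three jobs: it stores C4 at the acid oxidation level, it protects O7, and it releases O7–H exactly when the acetate is to be installed. The forward steps must give mono-reduction of the lactone and E selectivity in the iodoolefination.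

**C10–C11 and C14–C15 (key disconnection).** 14 is cut into the aldehyde 11, buta-1,3-diene 12 and dimethylzinc 13. Two neighbouring cuts were considered:
- C10–C11 alone needs a preformed pentenyl metal that reacts at its α-carbon, whereas allyl metals normally give the branched γ-adduct.
- C12=C13 would need an olefination or metathesis, with more steps and an open question of geometry.

The three-component cut uses two commodity reagents and removes six carbons, one stereocentre and one alkene at once. 11 is a C7 bicycle with three stereocentres and no alkene. The forward reaction must give 1,4-regiochemistry on the diene, E geometry, attack on the Felkin–Anh face of the aldehyde, and tolerance of the lactone.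

**Ring A and the lactone.** 11 comes from the primary alcohol 10 and its silyl ether 9. 9 is cut at O1–C6, C4–C5 and C4–O7 into the acyclic ene-diol 7 and carbon monoxide 8 (palladium-catalysed oxycarbonylation). Oxa-Michael or iodoetherification routes would need a separate step to bring in C4. The precursor loses both rings and the C6 stereocentre. The forward step must give 5-exo attack by O9, cis fusion, and survival of the silyl ether in acetic acid.

**C7 and C6–C7.** The anti diol 7 comes from the β-hydroxy enone 6 by hydroxyl-directed reduction. Direct vinyl addition to a β-alkoxy aldehyde was rejected because 1,3-induction is weak there. 6 is cut at C6–C7 into the Weinreb amide 4 and vinylmagnesium bromide 5. 4 comes from the β-hydroxy ester 3, the diol ester 2 and dimethyl (R)-malate 1, whose stereocentre becomes C9.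

## Roads not taken

**Alternative 1:** a furan–oxyallyl (4+3) cycloaddition.
- Cut: C5–C6 and C9–C10, with the future C4 as a ketone carbon bridging C5 and C10.
- Forward key step: a Zn–Cu couple reduces 1,1,3,3-tetrabromopropan-2-one A3 to an oxyallyl cation that adds across the 2- and 5-positions of furan A2; further reduction removes the remaining bromines and gives the meso bicyclic ketone A1.
- Merits: one step from very cheap materials, easily scaled, and it fixes C6 and C9 cis on ring A with two C–C bonds. In material cost and speed to the ring it is better than the plan chosen here.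
- Weak points:
  - A1 is meso, so a desymmetrisation must distinguish C7 from C8 and C5 from C10 before a single enantiomer exists.
  - Oxygen reagents attack the C7=C8 alkene on the open face, anti to the three-carbon bridge, which places O7 trans to C5 and C10; the target needs it cis, so an inversion or an intramolecular delivery is required.
  - The C4–C10 bond must later be cut by a Baeyer–Villiger oxidation whose regiochemistry is unbiased once the symmetry is broken.
  - Even then only the ring core with a C10 alcohol is in hand, and C11–C15 must still be attached.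
- Comparison: against the faster first step, the chosen plan offers absolute configuration from the pool, relay control of C7 and C6 with no inversion, and direct arrival at aldehyde 11.

**Alternative 2:** an allylsilane–aldehyde (3+2) annulation with silicon as a masked oxygen.
- Cut: C8–C9 and O1–C6.
- Forward key step: a boron Lewis acid promotes attack of the allylsilane terminus of A5 on the aldehyde A6, silicon shifts from C6 to C7, and the C9 alkoxide closes on C6 to give the silyl oxolane A4.
- Merits: the route is convergent and closes ring A with two bonds. The C10 carbinol and the whole C11–C15 chain with its E alkene arrive preformed in A6, so C10 does not depend on a late facial selectivity. On that point it is better than the chosen plan.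
- Weak points:
  - In A4 the silyl group at C7 is trans to the C6 side chain (3S), so C–Si oxidation with retention gives the C7 epimer of what is needed and an inversion must follow.
  - Oxidising a dimethyl(phenyl)silyl group requires an electrophilic dephenylation that endangers the C12=C13 alkene.
  - A5 and A6 each need an enantioselective synthesis, and A6 is an epimerisable α-silyloxy aldehyde.
- Comparison: the chosen plan sets O7 cis by construction through the lactone tether, needs no silicon-to-oxygen exchange next to an alkene, and has a correction sequence for C10 (see the fallback to step 9).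

**Alternative 3:** a temporary lactone that delivers O7 by iodolactonisation.
- Cut: C7–O.
- Forward key step: iodine and bicarbonate convert the dihydrofuranylacetic acid A8 into the cis-fused iodolactone A7, the C4 carboxylate adding to C7 and iodine to C8 on the opposite face.
- Merits: the cyclisation is reliable, cis fusion is automatic, and the C10 oxygen comes from the pool inside the dioxolane. C10 is therefore more secure than in the chosen plan.
- Weak points:
  - Iodine at C8 is a throwaway substituent that costs a reductive step.
  - A8 already contains C6, C9 and C10 on a 2,5-cis dihydrofuran and needs its own stereocontrolled synthesis.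
  - After the key step the dioxolane still has to be converted into the C11–C15 chain, or cleaved to the same aldehyde 11.
- Comparison: the chosen plan closes ring A and the lactone and brings in C4 in one step from an acyclic diol, with no atom introduced only to be removed, and builds C10–C15 in one operation.

Key step: step 9

Remark: dimethyl (R)-malate 1 is taken as the purchasable form of (R)-malic acid, and 12 and 13 are used as commercial solutions.

## Route

Step 1
Reactants: 1 dimethyl (R)-malate [dimethyl (2R)-2-hydroxybutanedioate]
Product: 2 methyl (3R)-3,4-dihydroxybutanoate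
Conditions: BH3·SMe2 (1.05 equiv), NaBH4 (5 mol %), THF, 0 °C to rt; then MeOH
Reagents that add atoms: none
Why: Hydroxyl-directed chemoselective ester reduction: the alkoxyborane formed at the C9 hydroxyl delivers hydride only to the neighbouring ester (C10), the remote ester (C7) is kept and the stereocentre is not touched.

Step 2
Reactants: 2 methyl (3R)-3,4-dihydroxybutanoate
Product: 3 methyl (3R)-4-[(tert-butyldiphenylsilyl)oxy]-3-hydroxybutanoate
Conditions: TBDPSCl (1.05 equiv), imidazole, CH2Cl2, 0 °C
Reagents that add atoms: tert-butyl(chloro)diphenylsilane, CC(C)(C)[Si](Cl)(c1ccccc1)c1ccccc1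
Why: Selective silylation of the primary hydroxyl by a bulky silyl chloride; the TBDPS ether is chosen because it has to survive acetic acid in steps 5 and 6.

Step 3
Reactants: 3 methyl (3R)-4-[(tert-butyldiphenylsilyl)oxy]-3-hydroxybutanoate
Product: 4 (3R)-4-[(tert-butyldiphenylsilyl)oxy]-3-hydroxy-N-methoxy-N-methylbutanamide
Conditions: MeNH(OMe)·HCl (2 equiv), i-PrMgCl (5 equiv), THF, −20 to 0 °C
Reagents that add atoms: N,O-dimethylhydroxylamine hydrochloride, CNOC.Cl
Why: Weinreb amide formation by aminolysis of the ester with the chloromagnesium amide; the β-hydroxyl is carried as its magnesium alkoxide and should not eliminate at this temperature.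

Step 4
Reactants: 4 (3R)-4-[(tert-butyldiphenylsilyl)oxy]-3-hydroxy-N-methoxy-N-methylbutanamide; 5 vinylmagnesium bromide
Product: 6 (5R)-6-[(tert-butyldiphenylsilyl)oxy]-5-hydroxyhex-1-en-3-one
Conditions: CH2=CHMgBr (3.5 equiv), THF, −78 to 0 °C; inverse quench into cold 1 M HCl
Reagents that add atoms: vinylmagnesium bromide, C=C[Mg]Br
Why: Weinreb ketone synthesis forms C6–C7; the chelated tetrahedral adduct prevents double addition, and the acidic inverse quench keeps the released amine protonated so that it cannot add to the vinyl ketone.

Step 5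
Reactants: 6 (5R)-6-[(tert-butyldiphenylsilyl)oxy]-5-hydroxyhex-1-en-3-one
Product: 7 (2R,4R)-1-[(tert-butyldiphenylsilyl)oxy]hex-5-ene-2,4-diol
Conditions: Me4NBH(OAc)3 (5 equiv), MeCN/AcOH (1:1), −30 °C
Reagents that add atoms: none
Why: Evans–Saksena reduction: the C9 hydroxyl exchanges an acetate on boron and hydride is delivered intramolecularly through a chair transition state, which should give the 1,3-anti diol (new C7 centre R); the reagent reduces the enone only at the carbonyl.

Step 6
Reactants: 7 (2R,4R)-1-[(tert-butyldiphenylsilyl)oxy]hex-5-ene-2,4-diol; 8 carbon monoxide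
Product: 9 (3aR,5R,6aR)-5-{[(tert-butyldiphenylsilyl)oxy]methyl}tetrahydrofuro[3,2-b]furan-2(3H)-one
Conditions: PdCl2 (10 mol %), CuCl2 (3 equiv), NaOAc (3 equiv), AcOH, CO (1 atm), rt
Reagents that add atoms: carbon monoxide, [C-]#[O+]
Why: Oxycarbonylation–bicyclisation of a pent-4-ene-1,3-diol under divalent palladium: 5-exo-trig oxypalladation by O9 closes ring A (O1–C6), CO inserts into the C5–Pd bond (C4) and O7 captures the acylpalladium to close the lactone. C6 is set cis to O7 because only the cis-fused bicycle can lactonise; CuCl2 returns zerovalent palladium to the divalent state.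

Step 7
Reactants: 9 (3aR,5R,6aR)-5-{[(tert-butyldiphenylsilyl)oxy]methyl}tetrahydrofuro[3,2-b]furan-2(3H)-one
Product: 10 (3aR,5R,6aR)-5-(hydroxymethyl)tetrahydrofuro[3,2-b]furan-2(3H)-one
Conditions: TBAF (1.2 equiv), AcOH (1.2 equiv), THF, 0 °C to rt
Reagents that add atoms: none
Why: Fluoride cleavage of the silyl ether; buffering with acetic acid keeps the medium non-basic so that the lactone is neither opened nor epimerised.

Step 8
Reactants: 10 (3aR,5R,6aR)-5-(hydroxymethyl)tetrahydrofuro[3,2-b]furan-2(3H)-one
Product: 11 (3aR,5R,6aR)-2-oxohexahydrofuro[3,2-b]furan-5-carbaldehyde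
Conditions: Dess–Martin periodinane (1.3 equiv), CH2Cl2, 0 °C to rt; crude aldehyde used at once
Reagents that add atoms: none
Why: Dess–Martin oxidation of the primary alcohol under non-basic conditions, chosen so that C9, now α to the aldehyde and on the concave face of the bicycle, does not epimerise.

Step 9
Reactants: 11 (3aR,5R,6aR)-2-oxohexahydrofuro[3,2-b]furan-5-carbaldehyde; 12 buta-1,3-diene; 13 dimethylzinc
Product: 14 (3aR,5R,6aR)-5-[(1S,3E)-1-hydroxyhex-3-enyl]tetrahydrofuro[3,2-b]furan-2(3H)-one
Conditions: Ni(acac)2 (10 mol %), buta-1,3-diene (4 equiv), Me2Zn (2.4 equiv), THF, 0 °C to rt, slow addition of 11; aq. NH4Cl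
Reagents that add atoms: buta-1,3-diene, C=CC=C; dimethylzinc, C[Zn]C
Why: Me2Zn reduces Ni(acac)2 to zerovalent nickel, which binds the diene and the zinc-activated aldehyde and couples them oxidatively to an oxanickelacycle with a syn-π-allyl terminus, forming C10–C11. Methyl then passes from zinc to nickel while the oxygen goes to zinc, and reductive elimination at the far allyl carbon forms C14–C15, leaves C12=C13 E and regenerates zerovalent nickel; no ring is closed. The closest known reaction type is this same nickel-catalysed three-component union of Me2Zn, 1,3-dienes and aldehydes to (E)-hex-3-en-1-ols, established for aliphatic aldehydes, and nickel-catalysed reductive couplings of α-alkoxy aldehydes are known to follow the Felkin–Anh sense. The new C10 centre is controlled by C9: with the C9–O1 bond anti to the forming C10–C11 bond, the nickel-bound diene passes C9–H and not C8H2, which should give the (10S) alcohol, anti to O1. The step needs this facial selectivity (a zinc chelate between O1 and the carbonyl oxygen would lead to 10R), 1,4-regiochemistry with E geometry, and coupling that is faster than direct methyl transfer or enolisation at C9. The substrate supports this through the rigid cis-fused bicycle and a ring ether that should chelate zinc poorly in THF, and the lactone is inert to Me2Zn. Me2Zn has no β-hydrogen, so reductive homoallylation cannot compete, and low temperature with slow addition of 11 should keep uncatalysed methylation down.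

Step 10
Reactants: 14 (3aR,5R,6aR)-5-[(1S,3E)-1-hydroxyhex-3-enyl]tetrahydrofuro[3,2-b]furan-2(3H)-one
Product: 15 (3aR,5R,6aR)-5-[(1S,3E)-1-{[tert-butyl(dimethyl)silyl]oxy}hex-3-enyl]tetrahydrofuro[3,2-b]furan-2(3H)-one
Conditions: TBSOTf (1.3 equiv), 2,6-lutidine, CH2Cl2, −78 to 0 °C
Reagents that add atoms: tert-butyldimethylsilyl trifluoromethanesulfonate, CC(C)(C)[Si](C)(C)OS(=O)(=O)C(F)(F)F
Why: Silylation of a hindered secondary alcohol with a silyl triflate and a hindered base; it marks O10 so that O7 alone is free for acetylation later.

Step 11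
Reactants: 15 (3aR,5R,6aR)-5-[(1S,3E)-1-{[tert-butyl(dimethyl)silyl]oxy}hex-3-enyl]tetrahydrofuro[3,2-b]furan-2(3H)-one
Product: 16 (3aR,5R,6aR)-5-[(1S,3E)-1-{[tert-butyl(dimethyl)silyl]oxy}hex-3-enyl]hexahydrofuro[3,2-b]furan-2-ol (both C4 anomers)
Conditions: i-Bu2AlH (1.2 equiv), CH2Cl2, −78 °C; aq. potassium sodium tartrate
Reagents that add atoms: none
Why: Partial reduction of a γ-lactone to the lactol; the tetrahedral aluminium acetal is stable at −78 °C, so over-reduction to the diol should not occur.

Step 12
Reactants: 16 (3aR,5R,6aR)-5-[(1S,3E)-1-{[tert-butyl(dimethyl)silyl]oxy}hex-3-enyl]hexahydrofuro[3,2-b]furan-2-ol; 17 iodoform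
Product: 19 (2R,3R,5R)-5-[(1S,3E)-1-{[tert-butyl(dimethyl)silyl]oxy}hex-3-enyl]-2-[(2E)-3-iodoprop-2-enyl]oxolan-3-ol, via hydroxy aldehyde 18 (not isolated)
Conditions: CrCl2 (8 equiv), CHI3 (3 equiv), THF/1,4-dioxane (1:6), 0 °C to rt
Reagents that add atoms: iodoform, IC(I)I
Why: Takai olefination: the geminal dichromium reagent formed from CHI3 and divalent chromium adds to the open-chain tautomer 18 of the lactol, and anti elimination from the β-oxido dichromium adduct should give the (E)-iodoalkene (C3=C4). The neutral conditions spare the β-alkoxy aldehyde and set O7–H free.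

Step 13
Reactants: 19 (2R,3R,5R)-5-[(1S,3E)-1-{[tert-butyl(dimethyl)silyl]oxy}hex-3-enyl]-2-[(2E)-3-iodoprop-2-enyl]oxolan-3-ol; 20 trimethylsilylacetylene
Product: 21 (2R,3R,5R)-5-[(1S,3E)-1-{[tert-butyl(dimethyl)silyl]oxy}hex-3-enyl]-2-[(2E)-5-(trimethylsilyl)pent-2-en-4-ynyl]oxolan-3-ol
Conditions: PdCl2(PPh3)2 (5 mol %), CuI (10 mol %), Et3N, THF, rt
Reagents that add atoms: ethynyl(trimethyl)silane, C#C[Si](C)(C)C
Why: Sonogashira coupling forms C2–C3 with retention of the E geometry (oxidative addition of the iodoalkene to zerovalent palladium, transmetalation from the copper acetylide); the free hydroxyl and the silyl ether are tolerated.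

Step 14
Reactants: 21 (2R,3R,5R)-5-[(1S,3E)-1-{[tert-butyl(dimethyl)silyl]oxy}hex-3-enyl]-2-[(2E)-5-(trimethylsilyl)pent-2-en-4-ynyl]oxolan-3-ol
Product: 22 (2R,3R,5R)-5-[(1S,3E)-1-{[tert-butyl(dimethyl)silyl]oxy}hex-3-enyl]-2-[(2E)-5-(trimethylsilyl)pent-2-en-4-ynyl]oxolan-3-yl acetate
Conditions: Ac2O, pyridine, DMAP (cat.), CH2Cl2, rt
Reagents that add atoms: acetic anhydride, CC(=O)OC(C)=O
Why: DMAP-catalysed acylation of the only free hydroxyl (O7); no stereocentre is affected.

Step 15
Reactants: 22 (2R,3R,5R)-5-[(1S,3E)-1-{[tert-butyl(dimethyl)silyl]oxy}hex-3-enyl]-2-[(2E)-5-(trimethylsilyl)pent-2-en-4-ynyl]oxolan-3-yl acetate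
Product: 23 (2R,3R,5R)-5-[(1S,3E)-1-hydroxyhex-3-enyl]-2-[(2E)-pent-2-en-4-ynyl]oxolan-3-yl acetate
Conditions: TBAF (3 equiv), AcOH (3 equiv), THF, 0 °C to rt
Reagents that add atoms: none
Why: Fluoride removes the alkynyl trimethylsilyl group and the O10 silyl ether in one operation; the acetic acid buffer protects the acetate, and acyl migration from O7 to O10 would need a seven-membered transition state.

Step 16
Reactants: 23 (2R,3R,5R)-5-[(1S,3E)-1-hydroxyhex-3-enyl]-2-[(2E)-pent-2-en-4-ynyl]oxolan-3-yl acetate
Product: 24 trans-kumausyne, (2R,3R,5R)-5-[(1R,3E)-1-bromohex-3-enyl]-2-[(2E)-pent-2-en-4-ynyl]oxolan-3-yl acetate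
Conditions: CBr4 (3 equiv), P(n-C8H17)3 (3 equiv), toluene, 70 °C
Reagents that add atoms: carbon tetrabromide, BrC(Br)(Br)Br
Why: Appel reaction: the alkoxyphosphonium ion at O10 is displaced by bromide in an SN2 step, so the (10S) alcohol should give the (10R) bromide; the neutral medium leaves the acetate and the enyne alone.

## Compound list

1 | dimethyl (R)-malate, dimethyl (2R)-2-hydroxybutanedioate | COC(=O)C[C@@H](O)C(=O)OC | starting material
2 | methyl (3R)-3,4-dihydroxybutanoate | COC(=O)C[C@@H](O)CO | intermediate
3 | methyl (3R)-4-[(tert-butyldiphenylsilyl)oxy]-3-hydroxybutanoate | COC(=O)C[C@@H](O)CO[Si](c1ccccc1)(c1ccccc1)C(C)(C)C | intermediate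
4 | (3R)-4-[(tert-butyldiphenylsilyl)oxy]-3-hydroxy-N-methoxy-N-methylbutanamide | CON(C)C(=O)C[C@@H](O)CO[Si](c1ccccc1)(c1ccccc1)C(C)(C)C | intermediate
5 | vinylmagnesium bromide | C=C[Mg]Br | starting material
6 | (5R)-6-[(tert-butyldiphenylsilyl)oxy]-5-hydroxyhex-1-en-3-one | C=CC(=O)C[C@@H](O)CO[Si](c1ccccc1)(c1ccccc1)C(C)(C)C | intermediate
7 | (2R,4R)-1-[(tert-butyldiphenylsilyl)oxy]hex-5-ene-2,4-diol | C=C[C@H](O)C[C@@H](O)CO[Si](c1ccccc1)(c1ccccc1)C(C)(C)C | intermediate
8 | carbon monoxide | [C-]#[O+] | starting material
9 | (3aR,5R,6aR)-5-{[(tert-butyldiphenylsilyl)oxy]methyl}tetrahydrofuro[3,2-b]furan-2(3H)-one | O=C1C[C@H]2O[C@@H](CO[Si](c3ccccc3)(c3ccccc3)C(C)(C)C)C[C@H]2O1 | intermediate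
10 | (3aR,5R,6aR)-5-(hydroxymethyl)tetrahydrofuro[3,2-b]furan-2(3H)-one | O=C1C[C@H]2O[C@@H](CO)C[C@H]2O1 | intermediate
11 | (3aR,5R,6aR)-2-oxohexahydrofuro[3,2-b]furan-5-carbaldehyde | O=C1C[C@H]2O[C@@H](C=O)C[C@H]2O1 | intermediate
12 | buta-1,3-diene | C=CC=C | starting material
13 | dimethylzinc | C[Zn]C | starting material
14 | (3aR,5R,6aR)-5-[(1S,3E)-1-hydroxyhex-3-enyl]tetrahydrofuro[3,2-b]furan-2(3H)-one | O=C1C[C@H]2O[C@@H]([C@@H](O)C/C=C/CC)C[C@H]2O1 | intermediate
15 | (3aR,5R,6aR)-5-[(1S,3E)-1-{[tert-butyl(dimethyl)silyl]oxy}hex-3-enyl]tetrahydrofuro[3,2-b]furan-2(3H)-one | O=C1C[C@H]2O[C@@H]([C@@H](O[Si](C)(C)C(C)(C)C)C/C=C/CC)C[C@H]2O1 | intermediate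
16 | (3aR,5R,6aR)-5-[(1S,3E)-1-{[tert-butyl(dimethyl)silyl]oxy}hex-3-enyl]hexahydrofuro[3,2-b]furan-2-ol (anomers) | OC1C[C@H]2O[C@@H]([C@@H](O[Si](C)(C)C(C)(C)C)C/C=C/CC)C[C@H]2O1 | intermediate
17 | iodoform | IC(I)I | starting material
18 | 2-{(2R,3R,5R)-5-[(1S,3E)-1-{[tert-butyl(dimethyl)silyl]oxy}hex-3-enyl]-3-hydroxyoxolan-2-yl}acetaldehyde | O=CC[C@H]1O[C@@H]([C@@H](O[Si](C)(C)C(C)(C)C)C/C=C/CC)C[C@H]1O | intermediate (not isolated)
19 | (2R,3R,5R)-5-[(1S,3E)-1-{[tert-butyl(dimethyl)silyl]oxy}hex-3-enyl]-2-[(2E)-3-iodoprop-2-enyl]oxolan-3-ol | I/C=C/C[C@H]1O[C@@H]([C@@H](O[Si](C)(C)C(C)(C)C)C/C=C/CC)C[C@H]1O | intermediate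
20 | trimethylsilylacetylene, ethynyl(trimethyl)silane | C#C[Si](C)(C)C | starting material
21 | (2R,3R,5R)-5-[(1S,3E)-1-{[tert-butyl(dimethyl)silyl]oxy}hex-3-enyl]-2-[(2E)-5-(trimethylsilyl)pent-2-en-4-ynyl]oxolan-3-ol | C[Si](C)(C)C#C/C=C/C[C@H]1O[C@@H]([C@@H](O[Si](C)(C)C(C)(C)C)C/C=C/CC)C[C@H]1O | intermediate
22 | (2R,3R,5R)-5-[(1S,3E)-1-{[tert-butyl(dimethyl)silyl]oxy}hex-3-enyl]-2-[(2E)-5-(trimethylsilyl)pent-2-en-4-ynyl]oxolan-3-yl acetate | C[Si](C)(C)C#C/C=C/C[C@H]1O[C@@H]([C@@H](O[Si](C)(C)C(C)(C)C)C/C=C/CC)C[C@H]1OC(C)=O | intermediate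
23 | (2R,3R,5R)-5-[(1S,3E)-1-hydroxyhex-3-enyl]-2-[(2E)-pent-2-en-4-ynyl]oxolan-3-yl acetate | C#C/C=C/C[C@H]1O[C@@H]([C@@H](O)C/C=C/CC)C[C@H]1OC(C)=O | intermediate
24 | trans-kumausyne, (2R,3R,5R)-5-[(1R,3E)-1-bromohex-3-enyl]-2-[(2E)-pent-2-en-4-ynyl]oxolan-3-yl acetate | C#C/C=C/C[C@H]1O[C@@H]([C@H](Br)C/C=C/CC)C[C@H]1OC(C)=O | target

## Step count and least certain steps

Total step count: 16. Longest linear sequence: 16 steps (1 to 24); the route is fully linear, and 5, 8, 12, 13, 17 and 20 are bought.

**Step 9 (key step).** The most likely failure is poor facial selectivity at C10, because a zinc chelate between O1 and the aldehyde oxygen competes with the Felkin–Anh arrangement; uncatalysed methyl transfer to the activated aldehyde is the second concern. The fallback keeps the three-component disconnection and moves the control of C10 to a reduction. It sets out from 11: the coupling is run as in step 9, and the mixture of 14 and its C10 epimer (3aR,5R,6aR)-5-[(1R,3E)-1-hydroxyhex-3-enyl]tetrahydrofuro[3,2-b]furan-2(3H)-one F1 is oxidised with Dess–Martin periodinane in CH2Cl2 to the ketone (3aR,5R,6aR)-5-[(3E)-hex-3-enoyl]tetrahydrofuro[3,2-b]furan-2(3H)-one F2. Reduction with Zn(BH4)2 in Et2O at −78 to −30 °C should then proceed through the five-membered zinc chelate of O1 and the ketone oxygen, with hydride entering from the side of C9–H; this gives the anti (10S) alcohol, and the lactone is inert to this hydride. The sequence comes back to the route at 14.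

**Step 16.** The most likely failure is elimination toward the conjugated C10–C13 diene, or participation of O1 leading to retention or ring-expanded products, because the activated carbinol is hindered, β to the ring oxygen and next to an allylic CH2. The fallback separates activation from displacement. It sets out from 23, which is converted with ClCH2SO2Cl and 2,6-lutidine in CH2Cl2 at 0 °C into the sulfonate (2R,3R,5R)-5-{(1S,3E)-1-[(chloromethanesulfonyl)oxy]hex-3-enyl}-2-[(2E)-pent-2-en-4-ynyl]oxolan-3-yl acetate F3. This very reactive but non-ionising leaving group is displaced by Bu4NBr in toluene at 40–60 °C in an SN2 step with inversion. The sequence comes back to the route at 24.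

**Step 6.** The most likely failure is incomplete turnover or competing Wacker-type oxidation and acetoxylation of the allylic alcohol, together with slow loss of the silyl ether in AcOH/CuCl2. The fallback brings in C4 by metathesis and closes ring A by conjugate addition. It sets out from 7, which undergoes cross-metathesis with methyl acrylate (second-generation Grubbs catalyst, (H2IMes)(PCy3)Cl2Ru=CHPh, CH2Cl2, 40 °C) to give methyl (2E,4R,6R)-7-[(tert-butyldiphenylsilyl)oxy]-4,6-dihydroxyhept-2-enoate F4. Catalytic NaOMe in MeOH, or DBU in toluene, should then induce a reversible 5-exo-trig oxa-Michael addition of O9 to C6. Only the isomer with C5 cis to O7 can lactonise, which drains the equilibrium. The sequence comes back to the route at 9.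

**Step 12.** The most likely failure is sluggish olefination, because little of the lactol is present as the open aldehyde, with erosion of the E/Z ratio on long reaction times. The fallback makes the iodoalkene by hydrometalation of an alkyne. It sets out from 16, which is homologated with dimethyl (1-diazo-2-oxopropyl)phosphonate and K2CO3 in MeOH at 0 °C (Ohira–Bestmann reaction, kept cold to avoid β-elimination of O1) to (2R,3R,5R)-5-[(1S,3E)-1-{[tert-butyl(dimethyl)silyl]oxy}hex-3-enyl]-2-(prop-2-ynyl)oxolan-3-ol F5. Hydrozirconation of the terminal alkyne with Cp2Zr(H)Cl (2.2 equiv, THF, rt; the internal alkene is much slower) and quenching with I2 should give the (E)-iodoalkene as a single isomer. The sequence comes back to the route at 19.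

## Further compounds

F1 | step 9 | (3aR,5R,6aR)-5-[(1R,3E)-1-hydroxyhex-3-enyl]tetrahydrofuro[3,2-b]furan-2(3H)-one | O=C1C[C@H]2O[C@@H]([C@H](O)C/C=C/CC)C[C@H]2O1
F2 | step 9 | (3aR,5R,6aR)-5-[(3E)-hex-3-enoyl]tetrahydrofuro[3,2-b]furan-2(3H)-one | O=C1C[C@H]2O[C@@H](C(=O)C/C=C/CC)C[C@H]2O1
F3 | step 16 | (2R,3R,5R)-5-{(1S,3E)-1-[(chloromethanesulfonyl)oxy]hex-3-enyl}-2-[(2E)-pent-2-en-4-ynyl]oxolan-3-yl acetate | C#C/C=C/C[C@H]1O[C@@H]([C@@H](OS(=O)(=O)CCl)C/C=C/CC)C[C@H]1OC(C)=O
F4 | step 6 | methyl (2E,4R,6R)-7-[(tert-butyldiphenylsilyl)oxy]-4,6-dihydroxyhept-2-enoate | COC(=O)/C=C/[C@H](O)C[C@@H](O)CO[Si](c1ccccc1)(c1ccccc1)C(C)(C)C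
F5 | step 12 | (2R,3R,5R)-5-[(1S,3E)-1-{[tert-butyl(dimethyl)silyl]oxy}hex-3-enyl]-2-(prop-2-ynyl)oxolan-3-ol | C#CC[C@H]1O[C@@H]([C@@H](O[Si](C)(C)C(C)(C)C)C/C=C/CC)C[C@H]1O
A1 | alternative 1 | (1R,5S)-8-oxabicyclo[3.2.1]oct-6-en-3-one (meso) | O=C1C[C@@H]2C=C[C@H](C1)O2
A2 | alternative 1 | furan | c1ccoc1
A3 | alternative 1 | 1,1,3,3-tetrabromopropan-2-one | O=C(C(Br)Br)C(Br)Br
A4 | alternative 2 | methyl 2-{(2R,3S,5R)-5-[(1S,3E)-1-(tert-butyldiphenylsilyloxy)hex-3-enyl]-3-[dimethyl(phenyl)silyl]oxolan-2-yl}acetate | COC(=O)C[C@H]1O[C@@H]([C@@H](O[Si](c2ccccc2)(c2ccccc2)C(C)(C)C)C/C=C/CC)C[C@@H]1[Si](C)(C)c1ccccc1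
A5 | alternative 2 | methyl (3S)-3-[dimethyl(phenyl)silyl]pent-4-enoate | COC(=O)C[C@@H](C=C)[Si](C)(C)c1ccccc1
A6 | alternative 2 | (2S,4E)-2-[(tert-butyldiphenylsilyl)oxy]hept-4-enal | O=C[C@@H](O[Si](c1ccccc1)(c1ccccc1)C(C)(C)C)C/C=C/CC
A7 | alternative 3 | (3aR,5S,6S,6aS)-5-[(4S)-2,2-dimethyl-1,3-dioxolan-4-yl]-6-iodotetrahydrofuro[3,2-b]furan-2(3H)-one | O=C1C[C@H]2O[C@@H]([C@@H]3COC(C)(C)O3)[C@H](I)[C@H]2O1
A8 | alternative 3 | 2-{(2R,5R)-5-[(4S)-2,2-dimethyl-1,3-dioxolan-4-yl]-2,5-dihydrofuran-2-yl}acetic acid | OC(=O)C[C@H]1O[C@@H]([C@@H]2COC(C)(C)O2)C=C1
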